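Time in the red run at 22 °C lifted side product from 13.4% to 27.7%, while target went from 20.3% to 20.1%. So for the hot south-west flask I reckoned with what the charge leaves for target.

| flask | starting material | coupling partner | capture agent | temperature | remark | time |
|---|---|---|---|---|---|---|
| amber | 0.28 M | 0.21 M | 0.060 M | −20 °C | run made earlier |  |
| red | 0.44 M | 0.21 M | 0.060 M | 22 °C | run made earlier |  |
| green | 0.20 M | 0.32 M | 0.060 M | −20 °C | run made earlier |  |
| south-west | 0.20 M | 0.210 M | 0.0600 M | 60 °C |  | 2.0 min |
| north | 0.20 M | 0.210 M | 0.0600 M | −15 °C |  | 2.0 min |
| north-east | 0.20 M | 0.210 M | 0.0600 M | 10 °C |  | 2.0 min |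
| west | 0.20 M | 0.210 M | 0.0600 M | 35 °C |  | 2.0 min |

| run | time / min | target / % | trapped intermediate / % | side product / % |
|---|---|---|---|---|
| amber | 12.0 | 0 | 3.8 | 0 |
| amber | 25.0 | 3.2 | 6.6 | 1.2 |
| amber | 40.0 | 3.7 | 13.4 | 2.4 |
| amber | 50.0 | 4.6 | 15.2 | 4.5 |
| amber | 80.0 | 11.9 | 18.2 | 7.1 |
| red | 1.50 | 20.3 | 7.5 | 13.4 |
| red | 3.00 | 22.0 | 8.2 | 18.3 |
| red | 4.00 | 22.3 | 10.1 | 19.8 |
| red | 6.00 | 21.4 | 11.2 | 23.7 |
| red | 8.00 | 20.1 | 9.9 | 27.7 |
| green | 8.00 | 0.9 | 3.1 | 0 |
| green | 20.0 | 2.2 | 9.6 | 1.3 |
| green | 40.0 | 8.0 | 17.8 | 4.3 |
| green | 80.0 | 17.0 | 27.7 | 5.1 |

(standard deviation of a reading: 1 percentage point)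

* which flask leads in share of target in all that became target or trapped intermediate or side product ("all alike" within 1.5 percentage points) (south-west / north / north-east / west / all alike)
* share of target in all that became target or trapped intermediate or side product, south-west
* share of target in all that became target or trapped intermediate or side product, north
* share of target in all that became target or trapped intermediate or side product, north-east
* share of target in all that became target or trapped intermediate or side product, west

- in percentages every species weighs as the starting material in it: one side product counts as two

1. I took one capture agent for each trapped intermediate. In south-west, [capture agent] over [starting material], as charged, was 30.0%. I called this the capture ceiling: the trapped intermediate the charge can carry, in percent of starting material. Trapped intermediate then equals the ceiling times the fraction of capture agent used. The green run, with the same ratio, read 27.7% at its last reading, less than the ceiling.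

2. Suppose the whole south-west charge reacted and trapped intermediate reached the ceiling. Then 70.0% stayed for target and side product. On that supposition the share of target, the selectivity, is that room divided by one plus the ratio of side product to target.

3. The early extreme used the first red reading, at 1.50 min. Its ratio was 0.660, which gave 42.2%.

4. The late extreme used the last red reading, at 8.00 min. Its ratio was 1.38, which gave 29.4%.

5. South-west was hotter than the red run, so I read its 2.0 min as a late time. But it held less starting material than the red run, which made this uncertain. I committed to about 29.4%.

6. The forecast gave 42% for south-west, above my figure, with 18% for north, 46% for north-east and 56% for west, so it put west first, and it held that “target is slowly lost to side product when warm”.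

7. The simulation put west in the lead at 54.4%, with north-east at 49.8%, north at 21.1% and south-west at 20.3%.

    starting material + open intermediate → side product (k = 0.0640 /M/s, Ea = 64.0 kJ/mol)
    open intermediate ⇌ target + released group (K = 0.220 M, k = 0.0720 /s, Ea = 74.0 kJ/mol, ΔH = −45.0 kJ/mol)
    open intermediate + capture agent → trapped intermediate (k = 0.300 /M/s, Ea = 41.0 kJ/mol)
    starting material + coupling partner ⇌ open intermediate (K = 190 /M, k = 0.280 /M/s, Ea = 62.0 kJ/mol, ΔH = −59.0 kJ/mol)
    (constants at 35 °C)

8. South-west came in below my figure. Its ratio of side product to target was 2.24, above my late reading. With 2.5% of its capture agent left, south-west held 29.3% of trapped intermediate, under its ceiling of 30.0%. The neighbour flask, like south-west but charged with 0.080 M of starting material, had a ceiling of 75.0%. With 24% of its capture agent left, that ceiling times the fraction of capture agent used gave 57.0%. That neighbour held 56.7% of trapped intermediate, and its share of target was 27.3%.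

The earlier runs and the new flask were generated by integration on assumed constants, and the scatter is random.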